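**Plan**

- Numbering used here: C1 (CHOAc), C2 (ring carbon of the ethylidene), C3 (CHCl), C4 (CMe2), C5 (CHBr), C6 (CH2). Retrosynthesis: C5–Br from C5–OH from C5=O; the Z allylic bromide from 1,3-shift of a tertiary C2 bromide bearing a vinyl group, itself from C2(Br)CHO; then the ring bonds C1–C2 and C3–C4 are cut together as a [4+2] cycloaddition.
- Forward: diene 5 (C1, C6, C5, C4; from 3-methylbutan-2-one) and (Z)-2-bromo-3-chloroacrolein 7 (C3, C2; from bromomalonaldehyde) are joined in one enantioselective Diels–Alder reaction that closes the only ring; then methylenation with bromide shift, unmasking of the C5 ketone, reduction, and bromide displacement.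
- Enabling feature: O at C1 and a heteroatom at C5 stand 1,3 across C6H2, next to the gem-dimethyl C4, which is the pattern of a 1-acyloxy-3-silyloxy-4,4-dimethyl diene. C3–Cl and the C2 ethylidene with its allylic bromine are a β-chloro-α-bromo enal in disguise: the α-bromine becomes the allylic bromine and the formyl carbon becomes the ethylidene CH.
- Stereochemistry: C1 and C3 (trans) come from the cycloaddition (E enol acetate, Z dienophile, endo formyl, chiral oxazaborolidinium for the absolute sense). C5 comes from a matched oxazaborolidine reduction to the axial alcohol followed by SN2 inversion. The Z alkene comes from thermodynamic control in the allylic bromide shift.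

Key step: step 4

Assumption: the (R)-oxazaborolidinium catalyst of step 4 is taken to give the (1S,5S,6S) adduct; if its sense of induction is the opposite, the (S)-catalyst is used and nothing else changes.

**Step 1**
Reactants: 1 3-methylbutan-2-one; 2 ethyl formate
Product: 4 (1E)-4-methyl-3-oxopent-1-en-1-yl acetate, via sodium enolate of 4-methyl-3-oxopentanal 3 (not isolated)
Conditions: NaH, Et2O, 0 °C to rt; volatiles removed; then AcCl, Et2O, 0 °C
Reagents that add atoms: acetyl chloride CC(=O)Cl
Why: Crossed Claisen condensation at the methyl group gives the stabilised enolate of the β-keto aldehyde, and O-acylation of this ambident enolate by the hard acyl chloride should give the E enol acetate.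

**Step 2**
Reactants: 4 (1E)-4-methyl-3-oxopent-1-en-1-yl acetate
Product: 5 (1E)-4-methyl-3-[(triisopropylsilyl)oxy]penta-1,3-dien-1-yl acetate
Conditions: i-Pr3SiOTf, Et3N, CH2Cl2, 0 °C to rt
Reagents that add atoms: triisopropylsilyl trifluoromethanesulfonate CC(C)[Si](C(C)C)(C(C)C)OS(=O)(=O)C(F)(F)F
Why: Silyl triflate/amine enolisation can only remove the isopropyl methine hydrogen (the other α-carbon is vinylic), which gives the tetrasubstituted silyl enol ether and so the 1-acetoxy-3-silyloxy diene with the E enol acetate unchanged.

**Step 3**
Reactants: 6 2-bromopropanedial (bromomalonaldehyde)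
Product: 7 (2Z)-2-bromo-3-chloroprop-2-enal
Conditions: (COCl)2, DMF (cat.), CH2Cl2, 0 °C to rt
Reagents that add atoms: oxalyl chloride O=C(Cl)C(=O)Cl
Why: Deoxychlorination of the enol of the 1,3-dialdehyde (a vinylogous acid) by the Vilsmeier-type reagent gives the vinylogous acid chloride; the Z isomer (chlorine anti to formyl) is expected as the more stable one, and the isomers can equilibrate by chloride addition–elimination.

**Step 4**
Reactants: 5 (1E)-4-methyl-3-[(triisopropylsilyl)oxy]penta-1,3-dien-1-yl acetate; 7 (2Z)-2-bromo-3-chloroprop-2-enal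
Product: 8 (1S,5S,6S)-6-bromo-5-chloro-6-formyl-4,4-dimethyl-3-[(triisopropylsilyl)oxy]cyclohex-2-en-1-yl acetate
Conditions: (R)-3,3-diphenyl-1-(2-methylphenyl)tetrahydro-1H,3H-pyrrolo[1,2-c][1,3,2]oxazaborole (20 mol%) activated by HNTf2 (18 mol%), CH2Cl2, −78 to −40 °C
Reagents that add atoms: none
Why: The protonated oxazaborolidine binds the formyl oxygen of 7 and lowers its LUMO, so that a normal-demand [4+2] cycloaddition with the electron-rich diene 5 takes place, concerted but asynchronous, with the bond from the dimethyl-bearing diene terminus to the chlorine-bearing β-carbon running ahead of the bond from the acetoxy-bearing terminus to the bromine-bearing α-carbon; the closest known reaction type is the oxazaborolidinium-catalysed enantioselective Diels–Alder reaction of 2-bromoacrolein and its β-substituted congeners with 2-silyloxy dienes. The cyclohexene ring, the only ring of the target, is closed by suprafacial [π4s+π2s] union of the two components, both new ring bonds forming on the same face of each partner. The acetoxy-bearing stereocentre follows from the E geometry of the enol acetate and the endo position of the boron-bound formyl group (acetoxy cis to formyl), the chlorine-bearing stereocentre from the Z geometry of 7 (chlorine trans to formyl, hence trans to acetoxy), the quaternary bromo-formyl centre from the same suprafacial addition (it is removed later), and the absolute sense from the catalyst, which shields one face of the bound enal. Regioselectivity is needed and is secured by the 1-acetoxy and 3-silyloxy donors, which both make the dimethyl terminus the nucleophilic end that seeks the β-carbon of the enal. Endo selectivity and retention of chlorine are also needed: the second bond must close before the β-chloro boron enolate of a stepwise path can expel chloride, which the weakly donating acetoxy group (in place of alkoxy or amino), the low temperature and the pre-organised endo geometry should secure.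

**Step 5**
Reactants: 8 (1S,5S,6S)-6-bromo-5-chloro-6-formyl-4,4-dimethyl-3-[(triisopropylsilyl)oxy]cyclohex-2-en-1-yl acetate
Product: 10 (1S,5R,6Z)-6-(2-bromoethylidene)-5-chloro-4,4-dimethyl-3-[(triisopropylsilyl)oxy]cyclohex-2-en-1-yl acetate, via tertiary allylic bromide 9 (not isolated)
Conditions: Ph3PCH3Br (1.05 equiv), KN(SiMe3)2 (1.0 equiv), THF, −78 °C; then LiBr (0.2 equiv), 0 °C to rt
Reagents that add atoms: methyltriphenylphosphonium bromide C[P+](c1ccccc1)(c1ccccc1)c1ccccc1.[Br-]
Why: Wittig methylenation of the aldehyde, which has no α-hydrogen, gives the tertiary allylic bromide 9, whose bromide-catalysed SN2′ 1,3-shift to the primary allylic bromide is downhill and reversible, so the alkene geometry is set under thermodynamic control in favour of Z, the only isomer in which CH2Br lies next to an axial C–Cl bond and avoids A(1,3) strain with the pseudo-equatorial acetoxy group.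

**Step 6**
Reactants: 10 (1S,5R,6Z)-6-(2-bromoethylidene)-5-chloro-4,4-dimethyl-3-[(triisopropylsilyl)oxy]cyclohex-2-en-1-yl acetate
Product: 11 (1S,3R)-2-[(Z)-2-bromoethylidene]-3-chloro-4,4-dimethyl-5-oxocyclohexyl acetate
Conditions: HF·pyridine, THF, 0 °C
Reagents that add atoms: none
Why: Protodesilylation of the silyl enol ether by buffered HF (carbon protonation, then loss of silicon as the fluorosilane) unmasks the ketone without base, so the β-acetoxy ketone should not eliminate and the allylic halides stay untouched; no stereocentre is formed.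

**Step 7**
Reactants: 11 (1S,3R)-2-[(Z)-2-bromoethylidene]-3-chloro-4,4-dimethyl-5-oxocyclohexyl acetate
Product: 12 (1S,3S,5S)-2-[(Z)-2-bromoethylidene]-3-chloro-5-hydroxy-4,4-dimethylcyclohexyl acetate
Conditions: (R)-1-methyl-3,3-diphenyltetrahydro-1H,3H-pyrrolo[1,2-c][1,3,2]oxazaborole (20 mol%), catecholborane, toluene, −78 °C
Reagents that add atoms: none
Why: Corey–Bakshi–Shibata reduction in which the (R)-oxazaborolidine places the quaternary α-carbon away from the catalyst and delivers hydride to the ketone face anti to the axial chlorine (equatorial attack), so catalyst and substrate control are matched and the axial (5S) alcohol, trans to the acetate, should result; catecholborane should leave the allylic halides and the trisubstituted alkene alone.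

**Step 8**
Reactants: 12 (1S,3S,5S)-2-[(Z)-2-bromoethylidene]-3-chloro-5-hydroxy-4,4-dimethylcyclohexyl acetate
Product: 14 (1S,3R,5R)-5-bromo-2-[(Z)-2-bromoethylidene]-3-chloro-4,4-dimethylcyclohexyl acetate (target), via axial triflate 13 (not isolated)
Conditions: Tf2O, 2,6-di-tert-butyl-4-methylpyridine, CH2Cl2, −78 °C; then n-Bu4NBr, toluene, −78 to 0 °C
Reagents that add atoms: tetrabutylammonium bromide CCCC[N+](CCCC)(CCCC)CCCC.[Br-]; trifluoromethanesulfonic anhydride (its atoms stay in 13 only) O=S(=O)(OS(=O)(=O)C(F)(F)F)C(F)(F)F
Why: Triflation of the axial alcohol and SN2 displacement by unsolvated bromide invert the carbinol carbon to the equatorial (5R) bromide, cis to the acetate; the non-nucleophilic base, the low temperature and the relief of syn-diaxial triflate/chlorine strain should favour bimolecular substitution over ionisation, and bromide exchange at the allylic bromide is degenerate and keeps the Z geometry.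

**Compound list**

1 | 3-methylbutan-2-one | CC(=O)C(C)C | starting material
2 | ethyl formate | CCOC=O | starting material
3 | sodium 4-methyl-3-oxopent-1-en-1-olate (sodium enolate of 4-methyl-3-oxopentanal) | [Na+].[O-]C=CC(=O)C(C)C | intermediate
4 | (1E)-4-methyl-3-oxopent-1-en-1-yl acetate | CC(=O)O/C=C/C(=O)C(C)C | intermediate
5 | (1E)-4-methyl-3-[(triisopropylsilyl)oxy]penta-1,3-dien-1-yl acetate | CC(=O)O/C=C/C(O[Si](C(C)C)(C(C)C)C(C)C)=C(C)C | intermediate
6 | 2-bromopropanedial (bromomalonaldehyde) | O=CC(Br)C=O | starting material
7 | (2Z)-2-bromo-3-chloroprop-2-enal (Cl cis to Br, trans to CHO) | Cl/C=C(Br)/C=O | intermediate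
8 | (1S,5S,6S)-6-bromo-5-chloro-6-formyl-4,4-dimethyl-3-[(triisopropylsilyl)oxy]cyclohex-2-en-1-yl acetate (OAc and CHO cis; Cl and Br on the other face) | CC(=O)O[C@H]1C=C(O[Si](C(C)C)(C(C)C)C(C)C)C(C)(C)[C@H](Cl)[C@@]1(Br)C=O | intermediate
9 | (1S,5S,6R)-6-bromo-5-chloro-6-ethenyl-4,4-dimethyl-3-[(triisopropylsilyl)oxy]cyclohex-2-en-1-yl acetate | CC(=O)O[C@H]1C=C(O[Si](C(C)C)(C(C)C)C(C)C)C(C)(C)[C@H](Cl)[C@@]1(Br)C=C | intermediate
10 | (1S,5R,6Z)-6-(2-bromoethylidene)-5-chloro-4,4-dimethyl-3-[(triisopropylsilyl)oxy]cyclohex-2-en-1-yl acetate (the 5-descriptor changes from 8 by priority only) | CC(=O)O[C@H]1C=C(O[Si](C(C)C)(C(C)C)C(C)C)C(C)(C)[C@H](Cl)/C1=C\CBr | intermediate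
11 | (1S,3R)-2-[(Z)-2-bromoethylidene]-3-chloro-4,4-dimethyl-5-oxocyclohexyl acetate | CC(=O)O[C@H]1CC(=O)C(C)(C)[C@H](Cl)/C1=C\CBr | intermediate
12 | (1S,3S,5S)-2-[(Z)-2-bromoethylidene]-3-chloro-5-hydroxy-4,4-dimethylcyclohexyl acetate (OH trans to OAc, cis to Cl; the 3-descriptor changes by priority only) | CC(=O)O[C@H]1C[C@H](O)C(C)(C)[C@H](Cl)/C1=C\CBr | intermediate
13 | (1S,3S,5S)-2-[(Z)-2-bromoethylidene]-3-chloro-4,4-dimethyl-5-[(trifluoromethanesulfonyl)oxy]cyclohexyl acetate | CC(=O)O[C@H]1C[C@H](OS(=O)(=O)C(F)(F)F)C(C)(C)[C@H](Cl)/C1=C\CBr | intermediate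
14 | (1S,3R,5R)-5-bromo-2-[(Z)-2-bromoethylidene]-3-chloro-4,4-dimethylcyclohexyl acetate | CC(=O)O[C@H]1C[C@@H](Br)C(C)(C)[C@H](Cl)/C1=C\CBr | target

**Count and risks**

Total steps: 8. Longest linear sequence: 7 (steps 1, 2, 4, 5, 6, 7, 8); step 3 is the one-step side branch to the dienophile.

Steps most likely to fail:

1. Step 4. The cycloaddition may become stepwise: conjugate addition of the silyl enol ether terminus, then expulsion of chloride from the β-chloro enolate instead of ring closure. Exo addition may also compete and erode the trans relation of acetoxy and chlorine. Fallback, from 5 and 7: the uncatalysed cycloaddition under high pressure (CH2Cl2, about 12 kbar, rt) is concerted, so no enolate is formed. It should give racemic 8, that is 8 together with its enantiomer (1R,5R,6R)-6-bromo-5-chloro-6-formyl-4,4-dimethyl-3-[(triisopropylsilyl)oxy]cyclohex-2-en-1-yl acetate F1. F1 is removed by preparative chromatography on a chiral stationary phase (cellulose tris(3,5-dimethylphenylcarbamate)), and the route is rejoined at 8.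

2. Step 8. Ionisation of the neopentyl-type secondary triflate, with methyl shift from the quaternary carbon or anti elimination towards the ring CH2, may outrun backside attack by bromide. Fallback, from 11: the substitution is run with retention on the other alcohol epimer, so that no backside approach past the axial methyl group is needed. Reduction of 11 with the (S)-enantiomer of the oxazaborolidine and catecholborane (catalyst control, hydride to the opposite face) should give the equatorial alcohol (1S,3S,5R)-2-[(Z)-2-bromoethylidene]-3-chloro-5-hydroxy-4,4-dimethylcyclohexyl acetate F3. Thionyl bromide without base in 1,4-dioxane at rt converts it into the bromosulfite (1S,3S,5R)-2-[(Z)-2-bromoethylidene]-5-[(bromosulfinyl)oxy]-3-chloro-4,4-dimethylcyclohexyl acetate F4, which should lose SO2 with internal return of bromide (SNi, retention) and come back to the route at 14.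

3. Step 5. The basic ylide may attack the bromine of the α-bromo aldehyde (halophilic attack) or dehydrohalogenate the adduct instead of adding to the formyl group. Fallback, from 8: Peterson olefination without a basic ylide. Addition of Me3SiCH2MgCl in the presence of CeCl3 (THF, −78 °C) should give the β-hydroxysilane (1S,5S,6R)-6-bromo-5-chloro-6-[1-hydroxy-2-(trimethylsilyl)ethyl]-4,4-dimethyl-3-[(triisopropylsilyl)oxy]cyclohex-2-en-1-yl acetate F2 (either carbinol epimer). Acid-promoted anti elimination (BF3·OEt2, CH2Cl2, −78 °C) then gives the tertiary allylic bromide 9, which rearranges to 10 as in the main route.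

**Further compounds**

F1 | step 4 | (1R,5R,6R)-6-bromo-5-chloro-6-formyl-4,4-dimethyl-3-[(triisopropylsilyl)oxy]cyclohex-2-en-1-yl acetate (enantiomer of 8) | CC(=O)O[C@@H]1C=C(O[Si](C(C)C)(C(C)C)C(C)C)C(C)(C)[C@@H](Cl)[C@]1(Br)C=O
F2 | step 5 | (1S,5S,6R)-6-bromo-5-chloro-6-[1-hydroxy-2-(trimethylsilyl)ethyl]-4,4-dimethyl-3-[(triisopropylsilyl)oxy]cyclohex-2-en-1-yl acetate | CC(=O)O[C@H]1C=C(O[Si](C(C)C)(C(C)C)C(C)C)C(C)(C)[C@H](Cl)[C@@]1(Br)C(O)C[Si](C)(C)C
F3 | step 8 | (1S,3S,5R)-2-[(Z)-2-bromoethylidene]-3-chloro-5-hydroxy-4,4-dimethylcyclohexyl acetate | CC(=O)O[C@H]1C[C@@H](O)C(C)(C)[C@H](Cl)/C1=C\CBr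
F4 | step 8 | (1S,3S,5R)-2-[(Z)-2-bromoethylidene]-5-[(bromosulfinyl)oxy]-3-chloro-4,4-dimethylcyclohexyl acetate | CC(=O)O[C@H]1C[C@@H](OS(Br)=O)C(C)(C)[C@H](Cl)/C1=C\CBr
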